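1. Endgame: target ⇐ C3 acetate, C8 isovalerate and C11=C13 methylenation on the epoxy lactone ⇐ trans-1,10-epoxide by attack of O10 on C1–Cl ⇐ 8,10-syn diol ⇐ β-hydroxy ketone 22.
2. Feature used: the epoxide carbon C10 (bearing C14 and oxygen) is β to the oxygenated C8 through C9, an aldol relationship, and C1 is α to C10. An intramolecular Mukaiyama aldol of the C8 silyl enol ether onto the C10 methyl ketone carrying chloride at C1 therefore forms C9–C10 and closes the ten-membered ring C1–C10.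
3. Precursor 21 ⇐ C10 ketone built beside the enol silane (hydroboration, enamine α-chlorination at C1, MeMgBr for C14, oxidation) ⇐ trans 4-acetyl-γ-lactone 14 ⇐ paraconic acid 12 from an Evans syn aldol/lactonisation of a succinate imide with Z-enal 6.
4. Enal 6 ⇐ 3-methylfuran-2(5H)-one: the ring fixes the 4Z olefin, and asymmetric allylboration of its lactol sets C3 and brings in C2, C1 and C10.
5. Ring order: γ-lactone (step 7), ten-membered carbocycle (step 16), epoxide (step 19).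

Key step: step 16

Numbering (germacranolide style): ring carbons C1–C10; C11 and C12 are the lactone α-carbon and carbonyl (C12–O–C6); C13 is the methylene on C11; C14 the methyl on C10; C15 the methyl on C4.
Remark on the chemistry: the C8 enol ether is carried as the tert-butyldimethylsilyl ether, not the trimethylsilyl ether. It has to be made while C8 is the only ketone (step 10) and then survive steps 11–15, and it also masks the base-labile β-acyloxy ketone.
Remark on the chemistry: chlorohydrin 20 is drawn as its expected major 10R epimer; both C10 epimers converge on 21.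

Step 1
Reactants: 1 3-methylfuran-2(5H)-one
Product: 2 3-methyl-2,5-dihydrofuran-2-ol (racemic lactol)
Conditions: iBu2AlH (1.05 equiv), CH2Cl2, −78 °C; aq KNaC4H4O6; used crude
Reagents that add atoms: none
Why: Lactone-to-lactol reduction at −78 °C leaves the ring olefin untouched and Z by constraint; the lactol is not stored because it dehydrates easily to 3-methylfuran.

Step 2
Reactants: 2 3-methyl-2,5-dihydrofuran-2-ol
Product: 3 (2Z,4S)-3-methylhepta-2,6-diene-1,4-diol
Conditions: (−)-Ipc2BOMe (2.2 equiv), CH2=CHCH2MgBr (2.1 equiv), Et2O, −78 °C → rt; then 2, −78 °C → rt; NaOH, H2O2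
Reagents that add atoms: (−)-B-allyldiisopinocampheylborane, C=CCB([C@@H]1C[C@@H]2C[C@H]([C@H]1C)C2(C)C)[C@@H]1C[C@@H]2C[C@H]([C@H]1C)C2(C)C, made in the flask from (−)-B-methoxydiisopinocampheylborane and allylmagnesium bromide, C=CC[Mg]Br
Why: Brown allylboration of the ring-opened (Z)-hydroxy enal through a chair transition state; the reagent derived from (+)-α-pinene should add allyl to the Si face and set C3 as S.

Step 3
Reactants: 3 (2Z,4S)-3-methylhepta-2,6-diene-1,4-diol
Product: 4 (2Z,4S)-1,4-bis(tert-butyldimethylsilyloxy)-3-methylhepta-2,6-diene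
Conditions: TBSCl (2.5 equiv), imidazole, DMF, rt
Reagents that add atoms: tert-butyldimethylsilyl chloride, CC(C)(C)[Si](C)(C)Cl
Why: Silyl ether formation at both hydroxyls masks O3 before C6 is oxidised, so the (Z)-4-hydroxy enal cannot close to a lactol.

Step 4
Reactants: 4 (2Z,4S)-1,4-bis(tert-butyldimethylsilyloxy)-3-methylhepta-2,6-diene
Product: 5 (2Z,4S)-4-(tert-butyldimethylsilyloxy)-3-methylhepta-2,6-dien-1-ol
Conditions: CSA (0.1 equiv), MeOH/CH2Cl2, −10 °C
Reagents that add atoms: none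
Why: Acid-catalysed methanolysis (selective desilylation) should remove the primary silyl ether much faster than the hindered secondary one.

Step 5
Reactants: 5 (2Z,4S)-4-(tert-butyldimethylsilyloxy)-3-methylhepta-2,6-dien-1-ol
Product: 6 (2Z,4S)-4-(tert-butyldimethylsilyloxy)-3-methylhepta-2,6-dienal
Conditions: MnO2 (excess), CH2Cl2, rt; used at once
Reagents that add atoms: none
Why: Allylic oxidation under neutral heterogeneous conditions should give the enal with the Z geometry intact.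

Step 6
Reactants: 7 (S)-4-benzyloxazolidin-2-one; 8 methyl 4-chloro-4-oxobutanoate
Product: 9 methyl 4-[(S)-4-benzyl-2-oxooxazolidin-3-yl]-4-oxobutanoate
Conditions: n-BuLi, THF, −78 °C; then 8, −78 → 0 °C
Reagents that add atoms: none
Why: N-Acylation of the lithiated oxazolidinone by the acid chloride (Evans auxiliary acylation) gives the succinate imide.

Step 7
Reactants: 9 methyl 4-[(S)-4-benzyl-2-oxooxazolidin-3-yl]-4-oxobutanoate; 6 (2Z,4S)-4-(tert-butyldimethylsilyloxy)-3-methylhepta-2,6-dienal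
Product: 11 (S)-4-benzyl-3-[(2R,3S)-2-[(1Z,3S)-3-(tert-butyldimethylsilyloxy)-2-methylhexa-1,5-dien-1-yl]-5-oxotetrahydrofuran-3-carbonyl]oxazolidin-2-one, via syn-aldol adduct 10 (not isolated)
Conditions: Bu2BOTf, iPr2NEt, CH2Cl2, −78 → 0 °C; 6, −78 → 0 °C; pH 7 buffer, MeOH, H2O2; then PPTS (cat.), CH2Cl2, rt
Reagents that add atoms: none
Why: Evans syn aldol of the Z boron enolate through a Zimmerman–Traxler chair, with the (S)-benzyl auxiliary fixing the enolate face, sets C7 and C6; the new C6 hydroxyl then closes on the methyl ester (5-exo-trig lactonisation) to the trans γ-lactone.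

Step 8
Reactants: 11 lactone imide
Product: 12 (2R,3S)-2-[(1Z,3S)-3-(tert-butyldimethylsilyloxy)-2-methylhexa-1,5-dien-1-yl]-5-oxotetrahydrofuran-3-carboxylic acid
Conditions: LiOH, H2O2, THF/H2O, 0 °C; Na2SO3; HCl to pH 3
Reagents that add atoms: hydrogen peroxide, OO (as LiOOH; supplies the hydroxyl oxygen of the acid)
Why: LiOOH attacks the exocyclic imide carbonyl selectively (Evans auxiliary hydrolysis), and acidification re-closes any opened lactone, so the trans paraconic acid should result with C7 untouched.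

Step 9
Reactants: 12 paraconic acid
Product: 14 (4S,5R)-4-acetyl-5-[(1Z,3S)-3-(tert-butyldimethylsilyloxy)-2-methylhexa-1,5-dien-1-yl]dihydrofuran-2(3H)-one, via acid chloride 13 (not isolated)
Conditions: (COCl)2, DMF (cat.), CH2Cl2, 0 °C; concentrate; Me2CuLi (from MeLi, CuI), Et2O, −78 °C
Reagents that add atoms: oxalyl chloride, ClC(=O)C(=O)Cl (chlorine of 13); lithium dimethylcuprate, [Li+].C[Cu-]C (methyl C9 of 14)
Why: Acid chloride formation followed by cuprate acylation at −78 °C stops at the methyl ketone and leaves the lactone alone.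

Step 10
Reactants: 14 methyl ketone
Product: 15 (4S,5R)-4-[1-(tert-butyldimethylsilyloxy)vinyl]-5-[(1Z,3S)-3-(tert-butyldimethylsilyloxy)-2-methylhexa-1,5-dien-1-yl]dihydrofuran-2(3H)-one
Conditions: LiN(SiMe3)2 (1.1 equiv), THF, −78 °C; TBSOTf, −78 °C; Et3N, aq NaHCO3
Reagents that add atoms: tert-butyldimethylsilyl trifluoromethanesulfonate, CC(C)(C)[Si](C)(C)OS(=O)(=O)C(F)(F)F
Why: Kinetic deprotonation takes the C9 methyl protons of the only ketone rather than the hindered C7 methine or the lactone CH2, and O-silylation (kinetic silyl enol ether formation) fixes the nucleophile regiochemistry.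

Step 11
Reactants: 15 enol silane diene
Product: 17 (4S,5R)-5-[(1Z,3S)-3-(tert-butyldimethylsilyloxy)-6-hydroxy-2-methylhex-1-en-1-yl]-4-[1-(tert-butyldimethylsilyloxy)vinyl]dihydrofuran-2(3H)-one, via pinacol boronate 16 (not isolated)
Conditions: [Ir(cod)Cl]2 (cat.), dppm (cat.), pinacolborane, CH2Cl2, rt; then NaBO3·4H2O, THF/H2O, rt
Reagents that add atoms: pinacolborane, CC1(C)OBOC1(C)C (boron of 16); sodium perborate tetrahydrate NaBO3·4H2O, [Na+].[Na+].O[B-]1(O)OO[B-](O)(O)OO1 (hydroxyl oxygen of 17)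
Why: Iridium-catalysed anti-Markovnikov hydroboration should select the monosubstituted terminal olefin over the 1,1-disubstituted enol ether and the trisubstituted olefin, and perborate oxidation of the C–B bond is mild enough for the enol silane and lactone.

Step 12
Reactants: 17 primary alcohol
Product: 18 (4S,5Z)-4-(tert-butyldimethylsilyloxy)-5-methyl-6-[(2R,3S)-5-oxo-3-[1-(tert-butyldimethylsilyloxy)vinyl]tetrahydrofuran-2-yl]hex-5-enal
Conditions: Dess–Martin periodinane, pyridine, CH2Cl2, 0 °C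
Reagents that add atoms: none
Why: Pyridine-buffered Dess–Martin oxidation gives the C10 aldehyde without the acid that would hydrolyse the enol silane.

Step 13
Reactants: 18 aldehyde
Product: 19 (2S,4S,5Z)-2-chloro-4-(tert-butyldimethylsilyloxy)-5-methyl-6-[(2R,3S)-5-oxo-3-[1-(tert-butyldimethylsilyloxy)vinyl]tetrahydrofuran-2-yl]hex-5-enal
Conditions: (5S)-5-benzyl-2,2,3-trimethylimidazolidin-4-one·CF3CO2H (10 mol %), 2,3,4,5,6,6-hexachlorocyclohexa-2,4-dien-1-one, acetone, −30 °C; used crude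
Reagents that add atoms: 2,3,4,5,6,6-hexachlorocyclohexa-2,4-dien-1-one, O=C1C(Cl)=C(Cl)C(Cl)=C(Cl)C1(Cl)Cl
Why: Enamine-catalysed α-chlorination, in which the benzyl group of the (5S) catalyst shields one face of the E enamine, should set C1 as S under catalyst control, while the far less nucleophilic silyl enol ether should be spared.

Step 14
Reactants: 19 α-chloro aldehyde
Product: 20 (4S,5R)-5-[(1Z,3S,5S,6R)-3-(tert-butyldimethylsilyloxy)-5-chloro-6-hydroxy-2-methylhept-1-en-1-yl]-4-[1-(tert-butyldimethylsilyloxy)vinyl]dihydrofuran-2(3H)-one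
Conditions: MeMgBr (1.3 equiv), THF/Et2O, −78 °C; aq NH4Cl
Reagents that add atoms: methylmagnesium bromide, C[Mg]Br
Why: Grignard 1,2-addition at −78 °C installs C14 while lactone and enol silane stay inert; the Cornforth-favoured 10R carbinol is of no consequence because C10 is oxidised next.

Step 15
Reactants: 20 chlorohydrin
Product: 21 (4S,5R)-5-[(1Z,3S,5S)-3-(tert-butyldimethylsilyloxy)-5-chloro-2-methyl-6-oxohept-1-en-1-yl]-4-[1-(tert-butyldimethylsilyloxy)vinyl]dihydrofuran-2(3H)-one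
Conditions: Dess–Martin periodinane, pyridine, CH2Cl2, 0 °C; rapid filtration through Et3N-deactivated silica
Reagents that add atoms: none
Why: Buffered Dess–Martin oxidation of a chlorohydrin gives the α-chloro ketone under non-basic conditions that should neither epimerise C1 nor cleave the enol silane.

Step 16
Reactants: 21 enol silane α-chloro ketone
Product: 22 (1S,3S,4Z,6R,7S,10R)-1-chloro-10-hydroxy-8-oxo-3-(tert-butyldimethylsilyloxy)-13-norgermacr-4-en-12,6-olide
Conditions: BF3·OEt2 (2 equiv), CH2Cl2, −78 → −40 °C, 21 added slowly to a final 1 mM; aq NaHCO3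
Reagents that add atoms: none
Why: BF3 binds the C10 ketone, which is more basic than the lactone and activated by the α-chlorine; the terminal enol-silane carbon C9 attacks it, fluoride transfer to silicon releases the silyl group, and the boron aldolate gives the free tertiary alcohol on work-up. The closest known reaction types are the intramolecular Mukaiyama aldol addition and Cornforth-type (polar Felkin–Anh) addition of enol nucleophiles to α-chloro ketones. The ten-membered ring closes in a 10-exo-trig (enol-endo) mode. The new stereocentre C10 is controlled by the C1 chloride: with a non-chelating Lewis acid the C–Cl bond lies opposed to the carbonyl and C9 enters past the C1 hydrogen, anti to C2, which should give 10R with O10 and Cl set for anti displacement. The step needs regioselectivity, which the preformed C8=C9 enol silane secures; chemoselectivity for the ketone over the lactone; and ring closure over oligomerisation, which high dilution and the pre-organisation by the Z olefin and the trans lactone should favour.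

Step 17
Reactants: 22 β-hydroxy ketone
Product: 23 (1S,3S,4Z,6R,7R,8S,10R)-1-chloro-8,10-dihydroxy-3-(tert-butyldimethylsilyloxy)-13-norgermacr-4-en-12,6-olide
Conditions: Et2BOMe, THF/MeOH (4:1), −78 °C; NaBH4, −78 °C; AcOH; MeOH azeotrope
Reagents that add atoms: none
Why: Narasaka–Prasad reduction: the boron chelate of O10 and the C8 carbonyl takes external hydride axially, which should give the 8,10-syn diol, that is 8S.

Step 18
Reactants: 23 diol
Product: 24 (1S,3S,4Z,6R,7S,8S,10R)-1-chloro-10-hydroxy-3-(tert-butyldimethylsilyloxy)-8-(triethylsilyloxy)-13-norgermacr-4-en-12,6-olide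
Conditions: TESCl (1.2 equiv), imidazole, CH2Cl2, 0 °C
Reagents that add atoms: chlorotriethylsilane, CC[Si](Cl)(CC)CC
Why: Silylation of the secondary C8 hydroxyl in preference to the tertiary C10 hydroxyl blocks translactonisation to O8 and keeps O10 free.

Step 19
Reactants: 24 chlorohydrin
Product: 25 (1R,3S,4Z,6R,7S,8S,10R)-1,10-epoxy-3-(tert-butyldimethylsilyloxy)-8-(triethylsilyloxy)-13-norgermacr-4-en-12,6-olide
Conditions: NaH (1.2 equiv), THF, 0 °C → rt
Reagents that add atoms: none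
Why: Intramolecular Williamson closure (3-exo-tet): the C10 alkoxide displaces the anti chloride with inversion at C1 to give the trans epoxide, and retro-aldol is excluded because C8 is no longer a ketone.

Step 20
Reactants: 25 epoxy lactone
Product: 26 (1R,3S,4Z,6R,7S,8S,10R)-13-(dimethylamino)-1,10-epoxy-3-(tert-butyldimethylsilyloxy)-8-(triethylsilyloxy)germacr-4-en-12,6-olide (C11 epimers)
Conditions: LiN(iPr)2 (1.2 equiv), THF, −78 °C; CH2=NMe2+ I−, −78 → 0 °C
Reagents that add atoms: N,N-dimethylmethyleneiminium iodide (Eschenmoser's salt), C=[N+](C)C.[I-]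
Why: Mannich aminomethylation of the lactone enolate at C11; the C11 configuration is irrelevant because it becomes sp2.

Step 21
Reactants: 26 Mannich base
Product: 28 (1R,3S,4Z,6R,7S,8S,10R)-1,10-epoxy-3-(tert-butyldimethylsilyloxy)-8-(triethylsilyloxy)germacra-4,11(13)-dien-12,6-olide, via trimethylammonium iodide 27 (not isolated)
Conditions: MeI, MeOH, rt; then aq NaHCO3, CH2Cl2, rt
Reagents that add atoms: iodomethane, CI (N-methyl of 27; nothing of it remains in 28)
Why: Quaternisation and E1cB elimination of trimethylamine give the exocyclic α-methylene lactone.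

Step 22
Reactants: 28 α-methylene lactone
Product: 29 (1R,3S,4Z,6R,7R,8S,10R)-1,10-epoxy-8-hydroxy-3-(tert-butyldimethylsilyloxy)germacra-4,11(13)-dien-12,6-olide
Conditions: HF·pyridine, pyridine (excess), THF, 0 °C
Reagents that add atoms: none
Why: Buffered HF·pyridine should cleave the triethylsilyl ether much faster than the hindered tert-butyldimethylsilyl ether (selective desilylation) while remaining mild enough for the epoxide.

Step 23
Reactants: 29 C8 alcohol
Product: 30 (1R,3S,4Z,6R,7R,8S,10R)-1,10-epoxy-8-(3-methylbutanoyloxy)-3-(tert-butyldimethylsilyloxy)germacra-4,11(13)-dien-12,6-olide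
Conditions: (Me2CHCH2CO)2O, Et3N, DMAP (cat.), CH2Cl2, 0 °C → rt
Reagents that add atoms: 3-methylbutanoic anhydride, CC(C)CC(=O)OC(=O)CC(C)C
Why: DMAP-catalysed acylation of the C8 hydroxyl with retention, fast enough to outrun translactonisation.

Step 24
Reactants: 30 isovalerate
Product: 31 (1R,3S,4Z,6R,7R,8S,10R)-1,10-epoxy-3-hydroxy-8-(3-methylbutanoyloxy)germacra-4,11(13)-dien-12,6-olide
Conditions: Bu4NF, AcOH (1:1), THF, 0 °C → rt
Reagents that add atoms: none
Why: Acetic acid-buffered fluoride desilylation frees O3 without base damage to the α-methylene lactone, the ester or the epoxide.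

Step 25
Reactants: 31 C3 alcohol
Product: 32 (1R,3S,4Z,6R,7R,8S,10R)-3-acetoxy-1,10-epoxy-8-(3-methylbutanoyloxy)germacra-4,11(13)-dien-12,6-olide (CNP0157657.1)
Conditions: Ac2O, pyridine, DMAP (cat.), CH2Cl2, 0 °C
Reagents that add atoms: acetic anhydride, CC(=O)OC(C)=O
Why: DMAP-catalysed acetylation of the allylic C3 hydroxyl with retention completes the target.

Compound list
1 | 3-methylfuran-2(5H)-one | CC1=CCOC1=O | starting material
2 | 3-methyl-2,5-dihydrofuran-2-ol (racemic lactol) | CC1=CCOC1O | intermediate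
3 | (2Z,4S)-3-methylhepta-2,6-diene-1,4-diol | OC/C=C(/C)[C@@H](O)CC=C | intermediate
4 | (2Z,4S)-1,4-bis(tert-butyldimethylsilyloxy)-3-methylhepta-2,6-diene | CC(C)(C)[Si](C)(C)OC/C=C(/C)[C@@H](O[Si](C)(C)C(C)(C)C)CC=C | intermediate
5 | (2Z,4S)-4-(tert-butyldimethylsilyloxy)-3-methylhepta-2,6-dien-1-ol | OC/C=C(/C)[C@@H](O[Si](C)(C)C(C)(C)C)CC=C | intermediate
6 | (2Z,4S)-4-(tert-butyldimethylsilyloxy)-3-methylhepta-2,6-dienal | O=C/C=C(/C)[C@@H](O[Si](C)(C)C(C)(C)C)CC=C | intermediate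
7 | (S)-4-benzyloxazolidin-2-one | O=C1N[C@@H](Cc2ccccc2)CO1 | starting material
8 | methyl 4-chloro-4-oxobutanoate | COC(=O)CCC(Cl)=O | starting material
9 | methyl 4-[(S)-4-benzyl-2-oxooxazolidin-3-yl]-4-oxobutanoate | COC(=O)CCC(=O)N1C(=O)OC[C@@H]1Cc1ccccc1 | intermediate
10 | methyl (3S,4R,5Z,7S)-3-[(S)-4-benzyl-2-oxooxazolidine-3-carbonyl]-7-(tert-butyldimethylsilyloxy)-4-hydroxy-6-methyldeca-5,9-dienoate (syn-aldol adduct, not isolated) | COC(=O)C[C@@H]([C@H](O)/C=C(/C)[C@@H](O[Si](C)(C)C(C)(C)C)CC=C)C(=O)N1C(=O)OC[C@@H]1Cc1ccccc1 | intermediate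
11 | (S)-4-benzyl-3-[(2R,3S)-2-[(1Z,3S)-3-(tert-butyldimethylsilyloxy)-2-methylhexa-1,5-dien-1-yl]-5-oxotetrahydrofuran-3-carbonyl]oxazolidin-2-one | O=C1C[C@H](C(=O)N2C(=O)OC[C@@H]2Cc2ccccc2)[C@@H](/C=C(/C)[C@@H](O[Si](C)(C)C(C)(C)C)CC=C)O1 | intermediate
12 | (2R,3S)-2-[(1Z,3S)-3-(tert-butyldimethylsilyloxy)-2-methylhexa-1,5-dien-1-yl]-5-oxotetrahydrofuran-3-carboxylic acid | O=C1C[C@H](C(=O)O)[C@@H](/C=C(/C)[C@@H](O[Si](C)(C)C(C)(C)C)CC=C)O1 | intermediate
13 | (2R,3S)-2-[(1Z,3S)-3-(tert-butyldimethylsilyloxy)-2-methylhexa-1,5-dien-1-yl]-5-oxotetrahydrofuran-3-carbonyl chloride (not isolated) | O=C1C[C@H](C(=O)Cl)[C@@H](/C=C(/C)[C@@H](O[Si](C)(C)C(C)(C)C)CC=C)O1 | intermediate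
14 | (4S,5R)-4-acetyl-5-[(1Z,3S)-3-(tert-butyldimethylsilyloxy)-2-methylhexa-1,5-dien-1-yl]dihydrofuran-2(3H)-one | O=C1C[C@H](C(C)=O)[C@@H](/C=C(/C)[C@@H](O[Si](C)(C)C(C)(C)C)CC=C)O1 | intermediate
15 | (4S,5R)-4-[1-(tert-butyldimethylsilyloxy)vinyl]-5-[(1Z,3S)-3-(tert-butyldimethylsilyloxy)-2-methylhexa-1,5-dien-1-yl]dihydrofuran-2(3H)-one | C=C(O[Si](C)(C)C(C)(C)C)[C@H]1CC(=O)O[C@@H]1/C=C(/C)[C@@H](O[Si](C)(C)C(C)(C)C)CC=C | intermediate
16 | pinacol boronate of 15 at C10 (not isolated) | C=C(O[Si](C)(C)C(C)(C)C)[C@H]1CC(=O)O[C@@H]1/C=C(/C)[C@@H](O[Si](C)(C)C(C)(C)C)CCCB1OC(C)(C)C(C)(C)O1 | intermediate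
17 | (4S,5R)-5-[(1Z,3S)-3-(tert-butyldimethylsilyloxy)-6-hydroxy-2-methylhex-1-en-1-yl]-4-[1-(tert-butyldimethylsilyloxy)vinyl]dihydrofuran-2(3H)-one | C=C(O[Si](C)(C)C(C)(C)C)[C@H]1CC(=O)O[C@@H]1/C=C(/C)[C@@H](O[Si](C)(C)C(C)(C)C)CCCO | intermediate
18 | (4S,5Z)-4-(tert-butyldimethylsilyloxy)-5-methyl-6-[(2R,3S)-5-oxo-3-[1-(tert-butyldimethylsilyloxy)vinyl]tetrahydrofuran-2-yl]hex-5-enal | C=C(O[Si](C)(C)C(C)(C)C)[C@H]1CC(=O)O[C@@H]1/C=C(/C)[C@@H](O[Si](C)(C)C(C)(C)C)CCC=O | intermediate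
19 | (2S,4S,5Z)-2-chloro-4-(tert-butyldimethylsilyloxy)-5-methyl-6-[(2R,3S)-5-oxo-3-[1-(tert-butyldimethylsilyloxy)vinyl]tetrahydrofuran-2-yl]hex-5-enal | C=C(O[Si](C)(C)C(C)(C)C)[C@H]1CC(=O)O[C@@H]1/C=C(/C)[C@@H](O[Si](C)(C)C(C)(C)C)C[C@H](Cl)C=O | intermediate
20 | (4S,5R)-5-[(1Z,3S,5S,6R)-3-(tert-butyldimethylsilyloxy)-5-chloro-6-hydroxy-2-methylhept-1-en-1-yl]-4-[1-(tert-butyldimethylsilyloxy)vinyl]dihydrofuran-2(3H)-one (major C10 epimer drawn) | C=C(O[Si](C)(C)C(C)(C)C)[C@H]1CC(=O)O[C@@H]1/C=C(/C)[C@@H](O[Si](C)(C)C(C)(C)C)C[C@H](Cl)[C@@H](C)O | intermediate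
21 | (4S,5R)-5-[(1Z,3S,5S)-3-(tert-butyldimethylsilyloxy)-5-chloro-2-methyl-6-oxohept-1-en-1-yl]-4-[1-(tert-butyldimethylsilyloxy)vinyl]dihydrofuran-2(3H)-one (key-step precursor) | C=C(O[Si](C)(C)C(C)(C)C)[C@H]1CC(=O)O[C@@H]1/C=C(/C)[C@@H](O[Si](C)(C)C(C)(C)C)C[C@H](Cl)C(C)=O | intermediate
22 | (1S,3S,4Z,6R,7S,10R)-1-chloro-10-hydroxy-8-oxo-3-(tert-butyldimethylsilyloxy)-13-norgermacr-4-en-12,6-olide (key-step product) | O=C1C[C@@](C)(O)[C@@H](Cl)C[C@H](O[Si](C)(C)C(C)(C)C)/C(C)=C\[C@H]2OC(=O)C[C@@H]21 | intermediate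
23 | (1S,3S,4Z,6R,7R,8S,10R)-1-chloro-8,10-dihydroxy-3-(tert-butyldimethylsilyloxy)-13-norgermacr-4-en-12,6-olide | O[C@H]1C[C@@](C)(O)[C@@H](Cl)C[C@H](O[Si](C)(C)C(C)(C)C)/C(C)=C\[C@H]2OC(=O)C[C@@H]21 | intermediate
24 | (1S,3S,4Z,6R,7S,8S,10R)-1-chloro-10-hydroxy-3-(tert-butyldimethylsilyloxy)-8-(triethylsilyloxy)-13-norgermacr-4-en-12,6-olide | CC[Si](CC)(CC)O[C@H]1C[C@@](C)(O)[C@@H](Cl)C[C@H](O[Si](C)(C)C(C)(C)C)/C(C)=C\[C@H]2OC(=O)C[C@@H]21 | intermediate
25 | (1R,3S,4Z,6R,7S,8S,10R)-1,10-epoxy-3-(tert-butyldimethylsilyloxy)-8-(triethylsilyloxy)-13-norgermacr-4-en-12,6-olide | C1C(=O)O[C@@H]2/C=C(/C)[C@@H](O[Si](C)(C)C(C)(C)C)C[C@H]3O[C@]3(C)C[C@H](O[Si](CC)(CC)CC)[C@@H]12 | intermediate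
26 | 13-(dimethylamino) derivative of 25 (C11 epimers) | CN(C)CC1C(=O)O[C@@H]2/C=C(/C)[C@@H](O[Si](C)(C)C(C)(C)C)C[C@H]3O[C@]3(C)C[C@H](O[Si](CC)(CC)CC)[C@@H]12 | intermediate
27 | 13-(trimethylammonio) iodide of 25 (not isolated) | C[N+](C)(C)CC1C(=O)O[C@@H]2/C=C(/C)[C@@H](O[Si](C)(C)C(C)(C)C)C[C@H]3O[C@]3(C)C[C@H](O[Si](CC)(CC)CC)[C@@H]12.[I-] | intermediate
28 | (1R,3S,4Z,6R,7S,8S,10R)-1,10-epoxy-3-(tert-butyldimethylsilyloxy)-8-(triethylsilyloxy)germacra-4,11(13)-dien-12,6-olide | C=C1C(=O)O[C@@H]2/C=C(/C)[C@@H](O[Si](C)(C)C(C)(C)C)C[C@H]3O[C@]3(C)C[C@H](O[Si](CC)(CC)CC)[C@@H]12 | intermediate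
29 | (1R,3S,4Z,6R,7R,8S,10R)-1,10-epoxy-8-hydroxy-3-(tert-butyldimethylsilyloxy)germacra-4,11(13)-dien-12,6-olide | C=C1C(=O)O[C@@H]2/C=C(/C)[C@@H](O[Si](C)(C)C(C)(C)C)C[C@H]3O[C@]3(C)C[C@H](O)[C@@H]12 | intermediate
30 | (1R,3S,4Z,6R,7R,8S,10R)-1,10-epoxy-8-(3-methylbutanoyloxy)-3-(tert-butyldimethylsilyloxy)germacra-4,11(13)-dien-12,6-olide | C=C1C(=O)O[C@@H]2/C=C(/C)[C@@H](O[Si](C)(C)C(C)(C)C)C[C@H]3O[C@]3(C)C[C@H](OC(=O)CC(C)C)[C@@H]12 | intermediate
31 | (1R,3S,4Z,6R,7R,8S,10R)-1,10-epoxy-3-hydroxy-8-(3-methylbutanoyloxy)germacra-4,11(13)-dien-12,6-olide | C=C1C(=O)O[C@@H]2/C=C(/C)[C@@H](O)C[C@H]3O[C@]3(C)C[C@H](OC(=O)CC(C)C)[C@@H]12 | intermediate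
32 | (1R,3S,4Z,6R,7R,8S,10R)-3-acetoxy-1,10-epoxy-8-(3-methylbutanoyloxy)germacra-4,11(13)-dien-12,6-olide (CNP0157657.1) | C=C1C(=O)O[C@@H]2/C=C(/C)[C@@H](OC(C)=O)C[C@H]3O[C@]3(C)C[C@H](OC(=O)CC(C)C)[C@@H]12 | target

Total step count: 25. Longest linear sequence: 24 steps (steps 1–5 and 7–25, from 3-methylfuran-2(5H)-one); the imide branch is one step (step 6).

Steps most likely to fail

Step 16. The enol silane may be protodesilylated before it reaches the ketone, the aldol may proceed between molecules instead of within one, or the C10 face may be poorly controlled in the medium-ring transition state. The fallback sets out from 21 and returns at 22. N-Bromosuccinimide (THF, NaHCO3, −20 °C) should convert the silyl enol ether regiospecifically into the bromomethyl ketone (4S,5R)-4-(bromoacetyl)-5-[(1Z,3S,5S)-3-(tert-butyldimethylsilyloxy)-5-chloro-2-methyl-6-oxohept-1-en-1-yl]dihydrofuran-2(3H)-one F1. Slow addition of this to activated Zn and Et2AlCl in THF at high dilution then gives an intramolecular Reformatsky reaction. Zinc should insert into the primary α-keto C–Br bond far faster than into the secondary C–Cl bond, and the non-chelated zinc enolate should add to the C10 ketone in the same Cornforth sense to give 22.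

Step 17. The medium ring rather than the boron chelate may decide the direction of hydride attack, or chelation at the tertiary alkoxide may be slow, so that facial selectivity at C8 is poor. The fallback sets out from 22 and returns at 23. Reduction with Me4NBH(OAc)3 (MeCN/AcOH, −30 °C; Evans–Saksena internal hydride delivery from the O10-bound borohydride) should give the 8,10-anti diol (8R)-epimer of 23 F2. Mitsunobu reaction with chloroacetic acid (PPh3, DIAD, toluene, 0 °C → rt; the tertiary hydroxyl does not take part) then inverts C8 to give the (8S)-chloroacetate of 23 F3. Thiourea (NaHCO3, EtOH, rt) removes the chloroacetyl group without closing the chlorohydrin and delivers 23.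

Step 13 (and the carriage of the silyl enol ether through steps 11–15). The acidic catalyst salt and the pentachlorophenol formed may protodesilylate the enol ether, or the chlorinating agent may attack it in competition with the enamine. The fallback sets out from 12 and returns at 20; it keeps C8 as a Weinreb amide until the chloride is in place.
- CDI, then MeNH(OMe)·HCl, converts 12 into the Weinreb amide F4.
- 9-BBN, then NaBO3·4H2O, gives the primary alcohol F5.
- Dess–Martin oxidation gives the aldehyde F6.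
- The same organocatalytic chlorination, now with no enol ether present, gives the (S)-α-chloro aldehyde F7.
- Excess MeMgBr (−78 → −20 °C) adds to the aldehyde and converts the Weinreb amide into the methyl ketone, giving the keto chlorohydrin F8.
- TMSCl and imidazole give the trimethylsilyl ether F9.
- LiN(SiMe3)2, then TBSOTf, gives the enol silane trimethylsilyl ether F10.
- Brief treatment with catalytic K2CO3 in MeOH at −20 °C should cleave only the alkyl trimethylsilyl ether and give 20.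

Further compounds
F1 | step 16 | (4S,5R)-4-(bromoacetyl)-5-[(1Z,3S,5S)-3-(tert-butyldimethylsilyloxy)-5-chloro-2-methyl-6-oxohept-1-en-1-yl]dihydrofuran-2(3H)-one | O=C1C[C@H](C(=O)CBr)[C@@H](/C=C(/C)[C@@H](O[Si](C)(C)C(C)(C)C)C[C@H](Cl)C(C)=O)O1
F2 | step 17 | (1S,3S,4Z,6R,7R,8R,10R)-1-chloro-8,10-dihydroxy-3-(tert-butyldimethylsilyloxy)-13-norgermacr-4-en-12,6-olide (8-epimer of 23) | O[C@@H]1C[C@@](C)(O)[C@@H](Cl)C[C@H](O[Si](C)(C)C(C)(C)C)/C(C)=C\[C@H]2OC(=O)C[C@@H]21
F3 | step 17 | (1S,3S,4Z,6R,7R,8S,10R)-1-chloro-8-(chloroacetoxy)-10-hydroxy-3-(tert-butyldimethylsilyloxy)-13-norgermacr-4-en-12,6-olide | ClCC(=O)O[C@H]1C[C@@](C)(O)[C@@H](Cl)C[C@H](O[Si](C)(C)C(C)(C)C)/C(C)=C\[C@H]2OC(=O)C[C@@H]21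
F4 | step 13 | (2R,3S)-2-[(1Z,3S)-3-(tert-butyldimethylsilyloxy)-2-methylhexa-1,5-dien-1-yl]-N-methoxy-N-methyl-5-oxotetrahydrofuran-3-carboxamide | O=C1C[C@H](C(=O)N(C)OC)[C@@H](/C=C(/C)[C@@H](O[Si](C)(C)C(C)(C)C)CC=C)O1
F5 | step 13 | (2R,3S)-2-[(1Z,3S)-3-(tert-butyldimethylsilyloxy)-6-hydroxy-2-methylhex-1-en-1-yl]-N-methoxy-N-methyl-5-oxotetrahydrofuran-3-carboxamide | O=C1C[C@H](C(=O)N(C)OC)[C@@H](/C=C(/C)[C@@H](O[Si](C)(C)C(C)(C)C)CCCO)O1
F6 | step 13 | (2R,3S)-2-[(1Z,3S)-3-(tert-butyldimethylsilyloxy)-2-methyl-6-oxohex-1-en-1-yl]-N-methoxy-N-methyl-5-oxotetrahydrofuran-3-carboxamide | O=C1C[C@H](C(=O)N(C)OC)[C@@H](/C=C(/C)[C@@H](O[Si](C)(C)C(C)(C)C)CCC=O)O1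
F7 | step 13 | (2R,3S)-2-[(1Z,3S,5S)-3-(tert-butyldimethylsilyloxy)-5-chloro-2-methyl-6-oxohex-1-en-1-yl]-N-methoxy-N-methyl-5-oxotetrahydrofuran-3-carboxamide | O=C1C[C@H](C(=O)N(C)OC)[C@@H](/C=C(/C)[C@@H](O[Si](C)(C)C(C)(C)C)C[C@H](Cl)C=O)O1
F8 | step 13 | (4S,5R)-4-acetyl-5-[(1Z,3S,5S,6R)-3-(tert-butyldimethylsilyloxy)-5-chloro-6-hydroxy-2-methylhept-1-en-1-yl]dihydrofuran-2(3H)-one | O=C1C[C@H](C(C)=O)[C@@H](/C=C(/C)[C@@H](O[Si](C)(C)C(C)(C)C)C[C@H](Cl)[C@@H](C)O)O1
F9 | step 13 | (4S,5R)-4-acetyl-5-[(1Z,3S,5S,6R)-3-(tert-butyldimethylsilyloxy)-5-chloro-2-methyl-6-(trimethylsilyloxy)hept-1-en-1-yl]dihydrofuran-2(3H)-one | O=C1C[C@H](C(C)=O)[C@@H](/C=C(/C)[C@@H](O[Si](C)(C)C(C)(C)C)C[C@H](Cl)[C@@H](C)O[Si](C)(C)C)O1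
F10 | step 13 | (4S,5R)-5-[(1Z,3S,5S,6R)-3-(tert-butyldimethylsilyloxy)-5-chloro-2-methyl-6-(trimethylsilyloxy)hept-1-en-1-yl]-4-[1-(tert-butyldimethylsilyloxy)vinyl]dihydrofuran-2(3H)-one | C=C(O[Si](C)(C)C(C)(C)C)[C@H]1CC(=O)O[C@@H]1/C=C(/C)[C@@H](O[Si](C)(C)C(C)(C)C)C[C@H](Cl)[C@@H](C)O[Si](C)(C)C
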